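Ring A is built last. It is cut so that C1′ (carrying the C5–CH2 bridge), C6′ (carrying CH2OMe), C5′ and C4′ come from an α-diazo enone, and C2′(OMe)–C3′H from methoxyacetylene. The key step exploits the ring A pattern itself: a free C4′ hydroxyl para to C1′ and meta to the C2′ methoxy group is what a vinylketene–alkoxyalkyne benzannulation delivers. One operation (Wolff shift, [2+2] addition, four-electron opening, six-electron closure) forms four C–C bonds and the complete ring. The precursor is the O6-silylated 8-methoxy-3-methylisocoumarin bearing a 2-diazo-4-(methoxymethyl)-3-oxopent-4-enyl chain at C5.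

Key step: step 12

Remarks on the chemistry:
- Locants: isocoumarin C1 (C=O), O2, C3 (Me), C4, C5 (bridge), C6 (OH), C8 (OMe). Ring A: C1′ (bridge carbon), C2′ (OMe), C4′ (OH), C6′ (CH2OMe).
- Methoxyacetylene is assumed not to be reliably purchasable and is made in step 11.
- The target is achiral. Compounds 14, 16 and 22 are racemic, and their stereocentres disappear again.
- The O6 silyl ether is essential in step 12: a free C6 phenol would add to the neighbouring ketene and close a dihydrocoumarin.

Step 1
Reactants: 1 methyl orsellinate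
Product: 2 methyl 2-hydroxy-6-methyl-4-[(triisopropylsilyl)oxy]benzoate
Conditions: i-Pr3SiCl (1.05 equiv), imidazole, DMF, 0 °C → rt
Reagents that add atoms: triisopropylsilyl chloride, CC(C)[Si](Cl)(C(C)C)C(C)C
Why: Imidazole-promoted O-silylation of a phenol; the C4 hydroxyl is the only unchelated one (the C2 hydroxyl is hydrogen-bonded to the ester and flanked by it), so the bulky chlorosilane should react at O4 alone.

Step 2
Reactants: 2 methyl 2-hydroxy-6-methyl-4-[(triisopropylsilyl)oxy]benzoate
Product: 3 methyl 2-methoxy-6-methyl-4-[(triisopropylsilyl)oxy]benzoate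
Conditions: MeI, K2CO3, acetone, 55 °C
Reagents that add atoms: iodomethane, CI
Why: Williamson ether synthesis on the remaining chelated phenol; the hindered aryl triisopropylsilyl ether should withstand anhydrous carbonate in acetone.

Step 3
Reactants: 3 methyl 2-methoxy-6-methyl-4-[(triisopropylsilyl)oxy]benzoate
Product: 4 methyl 3-iodo-6-methoxy-2-methyl-4-[(triisopropylsilyl)oxy]benzoate
Conditions: N-iodosuccinimide, CF3CO2H (cat.), MeCN, 0 °C → rt, dark
Reagents that add atoms: N-iodosuccinimide, O=C1CCC(=O)N1I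
Why: Electrophilic aromatic iodination; the free position para to the methoxy group (ortho to OSi and to the methyl) should be attacked, because the other free position is only ortho-activated and lies between two oxygen substituents, with the methoxy methyl pushed toward it by the ester.

Step 4
Reactants: 4 methyl 3-iodo-6-methoxy-2-methyl-4-[(triisopropylsilyl)oxy]benzoate; 5 N-methoxy-N-methylacetamide
Product: 7 methyl 3-iodo-6-methoxy-2-(2-oxopropyl)-4-[(triisopropylsilyl)oxy]benzoate, via lithiated ester 6 (not isolated)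
Conditions: LiN(i-Pr)2 (2.2 equiv), THF, −78 °C; then 5, −78 → −40 °C; aq. NH4Cl
Reagents that add atoms: none
Why: Lateral (benzylic) lithiation of an ortho-toluate followed by acylation with an N-methoxy-N-methylamide; the amide base deprotonates the methyl group next to the ester without exchanging the aryl iodide, and the chelated tetrahedral adduct prevents over-addition.

Step 5
Reactants: 7 methyl 3-iodo-6-methoxy-2-(2-oxopropyl)-4-[(triisopropylsilyl)oxy]benzoate
Product: 8 5-iodo-8-methoxy-3-methyl-6-[(triisopropylsilyl)oxy]-1H-isochromen-1-one (the 5-iodoisocoumarin)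
Conditions: TsOH·H2O (10 mol%), PhMe, 80 °C
Reagents that add atoms: none
Why: Acid-catalysed enol lactonization, in which the ketone enol oxygen attacks the neighbouring ester through a six-membered transition state and methanol is lost; acid avoids the carbon-acylation to a naphthalenediol that a base could cause, and the conditions are mild enough for the aryl iodide and aryl silyl ether.

Step 6
Reactants: 8 5-iodo-8-methoxy-3-methyl-6-[(triisopropylsilyl)oxy]-1H-isochromen-1-one; 9 allyl alcohol
Product: 10 3-{8-methoxy-3-methyl-1-oxo-6-[(triisopropylsilyl)oxy]-1H-isochromen-5-yl}propanal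
Conditions: Pd(OAc)2 (5 mol%), Bu4NCl, NaHCO3, DMF, 50–70 °C
Reagents that add atoms: none
Why: Heck reaction under ligand-free phase-transfer conditions; arylation of the terminal alkene carbon, β-hydride elimination toward the carbinol carbon and tautomerization should give the saturated aldehyde directly, and the iodide is chosen because C5 is flanked on both sides.

Step 7
Reactants: 11 2,3-dibromopropene
Product: 12 2-bromo-3-methoxyprop-1-ene
Conditions: NaOMe, MeOH, 0 °C → rt
Reagents that add atoms: sodium methoxide, [Na+].[O-]C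
Why: SN2 substitution at the allylic bromide; the vinylic bromide is inert to methoxide.

Step 8
Reactants: 12 2-bromo-3-methoxyprop-1-ene; 10 3-{8-methoxy-3-methyl-1-oxo-6-[(triisopropylsilyl)oxy]-1H-isochromen-5-yl}propanal
Product: 14 rac-5-[3-hydroxy-4-(methoxymethyl)pent-4-en-1-yl]-8-methoxy-3-methyl-6-[(triisopropylsilyl)oxy]-1H-isochromen-1-one, via vinyllithium 13 (not isolated)
Conditions: 12 (1.3 equiv), t-BuLi (2.6 equiv), Et2O, −78 °C; then 10, THF, −78 °C; aq. NH4Cl
Reagents that add atoms: none
Why: Bromine–lithium exchange followed by 1,2-addition of the vinyllithium to the aldehyde; at −78 °C the aldehyde should react far faster than the hindered, electron-rich lactone carbonyl, and the carbinol centre forms as a racemate that step 9 removes.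

Step 9
Reactants: 14 rac-5-[3-hydroxy-4-(methoxymethyl)pent-4-en-1-yl]-8-methoxy-3-methyl-6-[(triisopropylsilyl)oxy]-1H-isochromen-1-one
Product: 15 8-methoxy-5-[4-(methoxymethyl)-3-oxopent-4-en-1-yl]-3-methyl-6-[(triisopropylsilyl)oxy]-1H-isochromen-1-one
Conditions: Dess–Martin periodinane, CH2Cl2, 0 °C → rt
Reagents that add atoms: none
Why: Dess–Martin oxidation of the secondary allylic alcohol under near-neutral conditions that leave the silyl ether, the lactone and the exo-methylene group untouched.

Step 10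
Reactants: 15 8-methoxy-5-[4-(methoxymethyl)-3-oxopent-4-en-1-yl]-3-methyl-6-[(triisopropylsilyl)oxy]-1H-isochromen-1-one
Product: 17 5-[2-diazo-4-(methoxymethyl)-3-oxopent-4-en-1-yl]-8-methoxy-3-methyl-6-[(triisopropylsilyl)oxy]-1H-isochromen-1-one, via trifluoroacetyl diketone 16 (not isolated)
Conditions: LiN(SiMe3)2 (1.1 equiv), THF, −78 °C; CF3CO2CH2CF3, −78 °C; 5% aq. HCl; crude 16, MeSO2N3, Et3N, H2O (1 equiv), MeCN, rt
Reagents that add atoms: methanesulfonyl azide, CS(=O)(=O)N=[N+]=[N-] (the two diazo nitrogens); 2,2,2-trifluoroethyl trifluoroacetate, O=C(OCC(F)(F)F)C(F)(F)F (trifluoroacetyl group, carried by 16 only)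
Why: Detrifluoroacetylative diazo transfer; kinetic deprotonation at the only α′ position (the CH2 next to the ketone), Claisen-type trifluoroacetylation and reaction of the 1,3-diketone with the sulfonyl azide should deliver N2 with loss of the activating acyl group, a sequence suited to base-sensitive enones and faster than deprotonation of the isocoumarin methyl or the γ-CH2OMe.

Step 11
Reactants: 18 chloroacetaldehyde dimethyl acetal
Product: 20 methoxyacetylene, via sodium methoxyacetylide 19 (not isolated)
Conditions: NaNH2 (3 equiv), liq. NH3, −33 °C; then cold aq. NaCl; distilled into a cold trap, kept as a solution in ClCH2CH2Cl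
Reagents that add atoms: none
Why: Twofold base-induced elimination (HCl, then methanol) gives the acetylide, which is protonated on aqueous quench; the alkyne boils near room temperature and is used at once.

Step 12
Reactants: 17 5-[2-diazo-4-(methoxymethyl)-3-oxopent-4-en-1-yl]-8-methoxy-3-methyl-6-[(triisopropylsilyl)oxy]-1H-isochromen-1-one; 20 methoxyacetylene
Product: 25 5-[4-hydroxy-2-methoxy-6-(methoxymethyl)benzyl]-8-methoxy-3-methyl-6-[(triisopropylsilyl)oxy]-1H-isochromen-1-one, via vinylketene 21 (not isolated), via cyclobutenone 22 (not isolated), via dienylketene 23 (not isolated), via cyclohexadienone 24 (not isolated)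
Conditions: 20 (5 equiv), ClCH2CH2Cl (dilute), hν (violet LED, ca. 400 nm), 0–10 °C, sealed Pyrex tube; then 80 °C
Reagents that add atoms: none
Why: Photochemical Wolff rearrangement of 17 (loss of N2 and 1,2-shift of the 2-(methoxymethyl)vinyl group to the diazo carbon, forming C1′–C6′) gives vinylketene 21, whose carbonyl carbon bonds to the nucleophilic CH of methoxyacetylene and whose α-carbon bonds to the methoxy-bearing carbon in a [2+2] cycloaddition (C4′–C3′ and C1′–C2′) to give cyclobutenone 22. Four-electron electrocyclic opening of 22 breaks C4′–C1′ to give dienylketene 23, and ring A is closed by a thermal six-electron disrotatory electrocyclization (C4′–C5′) to dienone 24, which tautomerizes to the phenol. The closest known reaction type is the Danheiser benzannulation of α-diazo enones with alkoxyalkynes. No stereocentre remains, because the quaternary carbon of 22 is lost on ring opening. The regiochemistry needed (OH para and OMe ortho to the bridge carbon) is secured by the polarization of the alkoxyalkyne. Chemoselectivity is secured by the O6 silyl ether, which keeps that phenol from adding to the ketene, and by irradiating at the long-wavelength edge of the diazo ketone absorption, beyond the isocoumarin band.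

Step 13
Reactants: 25 5-[4-hydroxy-2-methoxy-6-(methoxymethyl)benzyl]-8-methoxy-3-methyl-6-[(triisopropylsilyl)oxy]-1H-isochromen-1-one
Product: 26 6-hydroxy-5-[4-hydroxy-2-methoxy-6-(methoxymethyl)benzyl]-8-methoxy-3-methyl-1H-isochromen-1-one (target)
Conditions: Bu4NF (1.1 equiv), AcOH (1.1 equiv), THF, 0 °C
Reagents that add atoms: none
Why: Fluoride-induced desilylation of the aryl silyl ether, buffered with acetic acid so that the lactone is not exposed to free phenoxide; the aryl methyl ethers and the benzylic methyl ether are inert.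

Compound list
1 | methyl orsellinate (methyl 2,4-dihydroxy-6-methylbenzoate) | COC(=O)c1c(C)cc(O)cc1O | starting material
2 | methyl 2-hydroxy-6-methyl-4-[(triisopropylsilyl)oxy]benzoate | COC(=O)c1c(C)cc(O[Si](C(C)C)(C(C)C)C(C)C)cc1O | intermediate
3 | methyl 2-methoxy-6-methyl-4-[(triisopropylsilyl)oxy]benzoate | COC(=O)c1c(C)cc(O[Si](C(C)C)(C(C)C)C(C)C)cc1OC | intermediate
4 | methyl 3-iodo-6-methoxy-2-methyl-4-[(triisopropylsilyl)oxy]benzoate | COC(=O)c1c(C)c(I)c(O[Si](C(C)C)(C(C)C)C(C)C)cc1OC | intermediate
5 | N-methoxy-N-methylacetamide | CC(=O)N(C)OC | starting material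
6 | methyl 3-iodo-2-(lithiomethyl)-6-methoxy-4-[(triisopropylsilyl)oxy]benzoate (lithiated ester) | [Li]Cc1c(I)c(O[Si](C(C)C)(C(C)C)C(C)C)cc(OC)c1C(=O)OC | intermediate
7 | methyl 3-iodo-6-methoxy-2-(2-oxopropyl)-4-[(triisopropylsilyl)oxy]benzoate | COC(=O)c1c(CC(C)=O)c(I)c(O[Si](C(C)C)(C(C)C)C(C)C)cc1OC | intermediate
8 | 5-iodo-8-methoxy-3-methyl-6-[(triisopropylsilyl)oxy]-1H-isochromen-1-one | Cc1cc2c(I)c(O[Si](C(C)C)(C(C)C)C(C)C)cc(OC)c2c(=O)o1 | intermediate
9 | allyl alcohol (prop-2-en-1-ol) | C=CCO | starting material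
10 | 3-{8-methoxy-3-methyl-1-oxo-6-[(triisopropylsilyl)oxy]-1H-isochromen-5-yl}propanal | Cc1cc2c(CCC=O)c(O[Si](C(C)C)(C(C)C)C(C)C)cc(OC)c2c(=O)o1 | intermediate
11 | 2,3-dibromopropene | C=C(Br)CBr | starting material
12 | 2-bromo-3-methoxyprop-1-ene | C=C(Br)COC | intermediate
13 | (3-methoxyprop-1-en-2-yl)lithium | [Li]C(=C)COC | intermediate
14 | rac-5-[3-hydroxy-4-(methoxymethyl)pent-4-en-1-yl]-8-methoxy-3-methyl-6-[(triisopropylsilyl)oxy]-1H-isochromen-1-one (racemic) | Cc1cc2c(CCC(O)C(=C)COC)c(O[Si](C(C)C)(C(C)C)C(C)C)cc(OC)c2c(=O)o1 | intermediate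
15 | 8-methoxy-5-[4-(methoxymethyl)-3-oxopent-4-en-1-yl]-3-methyl-6-[(triisopropylsilyl)oxy]-1H-isochromen-1-one | Cc1cc2c(CCC(=O)C(=C)COC)c(O[Si](C(C)C)(C(C)C)C(C)C)cc(OC)c2c(=O)o1 | intermediate
16 | 8-methoxy-5-[4-(methoxymethyl)-3-oxo-2-(trifluoroacetyl)pent-4-en-1-yl]-3-methyl-6-[(triisopropylsilyl)oxy]-1H-isochromen-1-one (racemic, enolizable) | Cc1cc2c(CC(C(=O)C(F)(F)F)C(=O)C(=C)COC)c(O[Si](C(C)C)(C(C)C)C(C)C)cc(OC)c2c(=O)o1 | intermediate
17 | 5-[2-diazo-4-(methoxymethyl)-3-oxopent-4-en-1-yl]-8-methoxy-3-methyl-6-[(triisopropylsilyl)oxy]-1H-isochromen-1-one | C=C(COC)C(=O)C(=[N+]=[N-])Cc1c(O[Si](C(C)C)(C(C)C)C(C)C)cc(OC)c2c(=O)oc(C)cc12 | intermediate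
18 | chloroacetaldehyde dimethyl acetal (2-chloro-1,1-dimethoxyethane) | COC(CCl)OC | starting material
19 | sodium methoxyacetylide | [Na+].[C-]#COC | intermediate
20 | methoxyacetylene | COC#C | intermediate
21 | vinylketene: 2-(isocoumarin-5-ylmethyl)-3-(methoxymethyl)buta-1,3-dien-1-one, isocoumarin = 8-methoxy-3-methyl-6-[(triisopropylsilyl)oxy]-1-oxo-1H-isochromen-5-yl | C=C(COC)C(=C=O)Cc1c(O[Si](C(C)C)(C(C)C)C(C)C)cc(OC)c2c(=O)oc(C)cc12 | intermediate
22 | cyclobutenone: rac-4-(isocoumarin-5-ylmethyl)-3-methoxy-4-(3-methoxyprop-1-en-2-yl)cyclobut-2-en-1-one (racemic) | C=C(COC)C1(Cc2c(O[Si](C(C)C)(C(C)C)C(C)C)cc(OC)c3c(=O)oc(C)cc23)C(OC)=CC1=O | intermediate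
23 | dienylketene: 4-(isocoumarin-5-ylmethyl)-3-methoxy-5-(methoxymethyl)hexa-1,3,5-trien-1-one, ketenyl CH and 3-methoxyprop-1-en-2-yl group cis on the central C=C | O=C=C/C(OC)=C(\C(=C)COC)Cc1c(O[Si](C(C)C)(C(C)C)C(C)C)cc(OC)c2c(=O)oc(C)cc12 | intermediate
24 | cyclohexadienone: 4-(isocoumarin-5-ylmethyl)-3-methoxy-5-(methoxymethyl)cyclohexa-2,4-dien-1-one | COCC1=C(Cc2c(O[Si](C(C)C)(C(C)C)C(C)C)cc(OC)c3c(=O)oc(C)cc23)C(OC)=CC(=O)C1 | intermediate
25 | 5-[4-hydroxy-2-methoxy-6-(methoxymethyl)benzyl]-8-methoxy-3-methyl-6-[(triisopropylsilyl)oxy]-1H-isochromen-1-one | COCc1cc(O)cc(OC)c1Cc1c(O[Si](C(C)C)(C(C)C)C(C)C)cc(OC)c2c(=O)oc(C)cc12 | intermediate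
26 | 6-hydroxy-5-[4-hydroxy-2-methoxy-6-(methoxymethyl)benzyl]-8-methoxy-3-methyl-1H-isochromen-1-one (CNP0481202.0) | COCc1cc(O)cc(OC)c1Cc1c(O)cc(OC)c2c(=O)oc(C)cc12 | target

Total step count: 13. Longest linear sequence: 11 steps (steps 1–6, 8–10, 12, 13 from methyl orsellinate); steps 7 and 11 are one-step side preparations.

Steps most likely to fail

1. Step 12. The light may be absorbed unproductively, or the diazo ketone may be consumed by cycloaddition onto an enone before it rearranges. The vinylketene may dimerize or be captured by the product phenol before it meets the volatile alkyne, or the hindered cyclobutenone may fail to open. The fallback sets out from 8 and returns at 25; it builds ring A by a Diels–Alder benzannulation instead. Carbonylative Sonogashira coupling of 8 with methyl propargyl ether (PdCl2(PPh3)2, CuI, Et3N, CO at 1 atm) should give the ynone 8-methoxy-5-(4-methoxybut-2-ynoyl)-3-methyl-6-[(triisopropylsilyl)oxy]-1H-isochromen-1-one F1. O-Silylation of 4,4-dimethoxybut-3-en-2-one (LiN(i-Pr)2, Me3SiCl) provides 1,1-dimethoxy-3-(trimethylsilyloxy)buta-1,3-diene F2. Heating F1 with F2 in toluene should give the cycloadduct 5-{[6,6-dimethoxy-2-(methoxymethyl)-4-(trimethylsilyloxy)cyclohexa-1,4-dien-1-yl]carbonyl}-8-methoxy-3-methyl-6-[(triisopropylsilyl)oxy]-1H-isochromen-1-one F3, the nucleophilic CH2 terminus of the diene bonding to the alkyne carbon that bears CH2OMe. Dilute acid then removes methanol and the trimethylsilyl group to give the diaryl ketone 5-[4-hydroxy-2-methoxy-6-(methoxymethyl)benzoyl]-8-methoxy-3-methyl-6-[(triisopropylsilyl)oxy]-1H-isochromen-1-one F4, with 4′-OH, 2′-OMe and 6′-CH2OMe already placed. Ionic hydrogenation of this electron-rich ketone (Et3SiH, CF3CO2H, CH2Cl2) reduces C=O to CH2 and gives 25.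

2. Step 10. The lithium enolate may add to the exo-methylene enone of a second molecule, proton removal may occur at the γ-CH2OMe, or the diazo enone may decompose on purification. The fallback sets out from 15 and returns at 16; it avoids any anionic enolate. Soft enolization with Me3SiOSO2CF3 and Et3N in CH2Cl2 at 0 °C should convert 15 into the neutral silyl dienol ether 8-methoxy-5-[(2Z)-4-(methoxymethyl)-3-(trimethylsilyloxy)penta-2,4-dien-1-yl]-3-methyl-6-[(triisopropylsilyl)oxy]-1H-isochromen-1-one F5. C-Acylation of F5 at its enol carbon with trifluoroacetic anhydride gives 16 after aqueous work-up, and diazo transfer with the sulfonyl azide then follows as in step 10.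

3. Step 6. Insertion of the alkene at the doubly flanked C5–Pd bond may be slow, so that reductive loss of iodine takes over, or β-hydride elimination may run toward the ring and give the cinnamyl alcohol. The fallback sets out from 8 and returns at 10; it uses a B-alkyl Suzuki–Miyaura coupling. Hydroboration of acrolein diethyl acetal (C=CC(OCC)OCC) with 9-BBN in THF gives 9-(3,3-diethoxypropyl)-9-borabicyclo[3.3.1]nonane F6. Coupling of F6 with 8 (PdCl2(dppf), K3PO4, THF/DMF/H2O, 60 °C) should give the acetal 5-(3,3-diethoxypropyl)-8-methoxy-3-methyl-6-[(triisopropylsilyl)oxy]-1H-isochromen-1-one F7. Mild acid hydrolysis (pyridinium p-toluenesulfonate, acetone/H2O) then releases aldehyde 10 without touching the aryl silyl ether.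

Further compounds
F1 | step 12 | 8-methoxy-5-(4-methoxybut-2-ynoyl)-3-methyl-6-[(triisopropylsilyl)oxy]-1H-isochromen-1-one | COCC#CC(=O)c1c(O[Si](C(C)C)(C(C)C)C(C)C)cc(OC)c2c(=O)oc(C)cc12
F2 | step 12 | 1,1-dimethoxy-3-(trimethylsilyloxy)buta-1,3-diene | C=C(O[Si](C)(C)C)C=C(OC)OC
F3 | step 12 | 5-{[6,6-dimethoxy-2-(methoxymethyl)-4-(trimethylsilyloxy)cyclohexa-1,4-dien-1-yl]carbonyl}-8-methoxy-3-methyl-6-[(triisopropylsilyl)oxy]-1H-isochromen-1-one | COCC1=C(C(=O)c2c(O[Si](C(C)C)(C(C)C)C(C)C)cc(OC)c3c(=O)oc(C)cc23)C(OC)(OC)C=C(O[Si](C)(C)C)C1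
F4 | step 12 | 5-[4-hydroxy-2-methoxy-6-(methoxymethyl)benzoyl]-8-methoxy-3-methyl-6-[(triisopropylsilyl)oxy]-1H-isochromen-1-one | COCc1cc(O)cc(OC)c1C(=O)c1c(O[Si](C(C)C)(C(C)C)C(C)C)cc(OC)c2c(=O)oc(C)cc12
F5 | step 10 | 8-methoxy-5-[(2Z)-4-(methoxymethyl)-3-(trimethylsilyloxy)penta-2,4-dien-1-yl]-3-methyl-6-[(triisopropylsilyl)oxy]-1H-isochromen-1-one | C=C(COC)/C(O[Si](C)(C)C)=C/Cc1c(O[Si](C(C)C)(C(C)C)C(C)C)cc(OC)c2c(=O)oc(C)cc12
F6 | step 6 | 9-(3,3-diethoxypropyl)-9-borabicyclo[3.3.1]nonane | CCOC(CCB1C2CCCC1CCC2)OCC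
F7 | step 6 | 5-(3,3-diethoxypropyl)-8-methoxy-3-methyl-6-[(triisopropylsilyl)oxy]-1H-isochromen-1-one | CCOC(CCc1c(O[Si](C(C)C)(C(C)C)C(C)C)cc(OC)c2c(=O)oc(C)cc12)OCC
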